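## Retrosynthetic overview

1. Ring B is cut at O2–C1 and C4–C4a. This gives a ring A enaminone and a methyl ketone. The enaminone has C1 masked as Me2N–CH=, chloride at C4a as leaving group, and the C5 chlorine already in place. The ketone carries C3, C4 and the (S) side chain.
2. C1 is removed as an amide acetal carbon, leaving (R)-4,5-dichloro-2-methyl-2-(propanoyloxy)cyclohex-4-ene-1,3-dione.
3. Key disconnection: C8a is taken out as a diazomethane carbon, and ring A contracts to the mirror-symmetric 4,5-dichloro-2-methyl-2-(propanoyloxy)cyclopent-4-ene-1,3-dione. In the forward sense, a catalyst-controlled one-carbon ring expansion (1,2-shift of a chlorovinyl carbon) makes ring A and sets C7.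
4. The cyclopentenedione goes back to 2-methylcyclopentane-1,3-dione and propanoic acid. The ketone goes back to (S)-2-methylbutan-1-ol through two E-selective Wittig olefinations.
5. Ring order: five-membered carbocycle (bought), then six-membered ring A (expansion), then pyran ring B (last step).

Assumption: the sense of induction in step 4 cannot be predicted with certainty. The route is drawn for the ligand antipode that gives (R)-11; both antipodes are accessible from D- or L-pipecolic acid.

## Route

Step 1
Reactants: 1 2-methylcyclopentane-1,3-dione; 2 propanoic acid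
Product: 4 1-methyl-2,5-dioxocyclopentyl propanoate, via bis(propanoyloxy)iodobenzene 3 (not isolated)
Conditions: PhIO (1.2 equiv), EtCO2H (solvent), rt, 30 min; then 1, 40 °C
Reagents that add atoms: none
Why: Alpha-acyloxylation of a 2-substituted 1,3-diketone by a trivalent-iodine dicarboxylate: the enol of 1 binds to the iodine of 3 and reductive ligand coupling delivers propanoate to C2, the only nucleophilic carbon, and 4 has a mirror plane, so no stereocentre arises.

Step 2
Reactants: 4 1-methyl-2,5-dioxocyclopentyl propanoate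
Product: 6 1-methyl-2,5-dioxocyclopent-3-en-1-yl propanoate, via 3-bromo-1-methyl-2,5-dioxocyclopentyl propanoate 5 (not isolated)
Conditions: CuBr2 (2.05 equiv), EtOAc–CHCl3 1:1, reflux; then Et3N (2.2 equiv), 0 °C
Reagents that add atoms: none
Why: Alpha-bromination of a ketone with CuBr2 followed by E1cB dehydrobromination is the standard entry to 2,2-disubstituted cyclopent-4-ene-1,3-diones, and the quaternary carbon cannot enolise, so the tertiary ester is untouched.

Step 3
Reactants: 6 1-methyl-2,5-dioxocyclopent-3-en-1-yl propanoate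
Product: 8 3,4-dichloro-1-methyl-2,5-dioxocyclopent-3-en-1-yl propanoate, via 3-chloro-1-methyl-2,5-dioxocyclopent-3-en-1-yl propanoate 7 (not isolated)
Conditions: PhICl2 (2.4 equiv), 2,6-lutidine (2.5 equiv), Bu4NCl (10 mol %), CH2Cl2, 0 → 40 °C
Reagents that add atoms: iodobenzene dichloride ClI(Cl)c1ccccc1
Why: Alpha-chlorination of an enone by chloride-triggered addition of a Cl2 equivalent and dehydrochlorination, run twice because each alkene carbon is alpha to one carbonyl (the same addition–elimination that turns quinones and maleimides into their dichlorides); racemic 7 is only passed through and 8 regains the mirror plane.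

Step 4
Reactants: 8 3,4-dichloro-1-methyl-2,5-dioxocyclopent-3-en-1-yl propanoate
Product: 11 (1R)-3,4-dichloro-1-methyl-2,6-dioxocyclohex-3-en-1-yl propanoate, via diazonium alkoxide adduct 9 (not isolated), via alpha-trimethylsilyl ketone 10 (not isolated)
Conditions: Me3SiCHN2 (1.0 equiv, slow addition), Sc(OTf)3 (10 mol %), the appropriate enantiomer of C2-symmetric 1,1'-(propane-1,3-diyl)bis{2-[(2,6-diisopropylphenyl)carbamoyl]piperidine 1-oxide} (11 mol %), 4 Å MS, CH2Cl2, −60 → −30 °C; then 10% aq citric acid–THF, 0 °C
Reagents that add atoms: (trimethylsilyl)diazomethane C[Si](C)(C)C=[N+]=[N-]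
Why: Proposed new method: catalytic enantioselective desymmetrising one-carbon ring expansion of a prochiral 2,2-disubstituted cyclopent-4-ene-1,3-dione; the chiral trivalent-scandium complex binds one of the two enantiotopic ketone oxygens (two-point binding together with the propanoate C=O fits the ligand pocket for only one of them); Me3SiCHN2 adds to that activated C=O to give 9, the fully substituted, chlorine-blocked C=C suppressing dipolar cycloaddition as in the carbonyl-selective attack of diazoalkanes on tetrahaloquinones; loss of N2 is coupled to a 1,2-shift of the sp2 chlorovinyl carbon rather than of the quaternary, doubly acceptor-substituted C7, so the new CH2 (C8a) enters between C8 and C4a, ring A becomes six-membered, and C7 becomes an (R) stereocentre solely through the choice of carbonyl group; the silyl group blocks a second homologation and is lost on mild acid work-up; closest known reaction type: Lewis-acid-catalysed diazoalkane–ketone homologation (Büchner–Curtius–Schlotterbeck or Tiffeneau–Demjanov-type ring expansion), known with Sc(OTf)3 for simple cycloalkanones and in asymmetric desymmetrising form for 4-substituted cyclohexanones, but not for cyclic 1,3-diones or ene-diones.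

Step 5
Reactants: 11 (1R)-3,4-dichloro-1-methyl-2,6-dioxocyclohex-3-en-1-yl propanoate
Product: 12 (1R,5E)-3,4-dichloro-5-[(dimethylamino)methylidene]-1-methyl-2,6-dioxocyclohex-3-en-1-yl propanoate
Conditions: Me2NCH(OMe)2 (1.2 equiv), toluene, 0 °C → rt
Reagents that add atoms: N,N-dimethylformamide dimethyl acetal COC(OC)N(C)C
Why: Aminomethylenation of an active methylene group with an amide acetal (enaminone formation): the C8a CH2, flanked by C8=O and the vinylogous C6=O, is the only acidic position, it protonates the acetal and the carbanion captures the resulting cation, so no free methoxide reaches the chlorides and C7 is not touched.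

Step 6
Reactants: 13 (S)-2-methylbutan-1-ol
Product: 15 (2E,4S)-2,4-dimethylhex-2-enal, via (S)-2-methylbutanal 14 (not isolated)
Conditions: 2,2,6,6-tetramethylpiperidin-1-oxyl (1 mol %), KBr (10 mol %), aq NaOCl (1.1 equiv, pH 9.5), CH2Cl2, 0 °C; dried CH2Cl2 layer, Ph3P=C(Me)CHO (1.1 equiv), 40 °C
Reagents that add atoms: 2-(triphenylphosphoranylidene)propanal CC(C=O)=P(c1ccccc1)(c1ccccc1)c1ccccc1
Why: Nitroxyl/hypochlorite (Anelli) oxidation, proven on this alcohol without racemisation, followed by Wittig olefination with a stabilised ylide (E-selective) on the undistilled aldehyde solution; the (S) centre comes from the chiral pool.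

Step 7
Reactants: 15 (2E,4S)-2,4-dimethylhex-2-enal
Product: 16 (3E,5E,7S)-5,7-dimethylnona-3,5-dien-2-one
Conditions: Ph3P=CHC(O)Me (1.5 equiv), toluene, 90 °C
Reagents that add atoms: 1-(triphenylphosphoranylidene)propan-2-one CC(=O)C=P(c1ccccc1)(c1ccccc1)c1ccccc1
Why: Wittig olefination with the stabilised acetonyl ylide under neutral conditions gives the (E)-enone and avoids gamma-deprotonation of 15, so the allylic stereocentre keeps its configuration.

Step 8
Reactants: 12 (1R,5E)-3,4-dichloro-5-[(dimethylamino)methylidene]-1-methyl-2,6-dioxocyclohex-3-en-1-yl propanoate; 16 (3E,5E,7S)-5,7-dimethylnona-3,5-dien-2-one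
Product: 19 sclerketide B, via lithium trienolate 17 (not isolated), via open keto enaminone 18 (not isolated)
Conditions: 16 (2.1 equiv), LiN(SiMe3)2 (2.0 equiv), THF, −78 °C; 12, −78 → −20 °C; then AcOH (20 equiv), rt → 40 °C
Reagents that add atoms: none
Why: The kinetic alpha'-enolate 17 replaces the beta-chloride at C4a by addition–elimination (vinylogous acyl substitution; C5–Cl is alpha and inert, and C1 is protected as a vinylogous amide whose adducts revert), and on acidification the enol oxygen of 18 attacks C1 and expels Me2NH (pyran closure of a 1,5-dicarbonyl equivalent), which forms ring B while C7 and the side-chain centre are spectators.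

## Compound list

1 | 2-methylcyclopentane-1,3-dione | CC1C(=O)CCC1=O | starting material
2 | propanoic acid | CCC(=O)O | starting material
3 | bis(propanoyloxy)iodobenzene | CCC(=O)OI(OC(=O)CC)c1ccccc1 | intermediate
4 | 1-methyl-2,5-dioxocyclopentyl propanoate (achiral) | CCC(=O)OC1(C)C(=O)CCC1=O | intermediate
5 | 3-bromo-1-methyl-2,5-dioxocyclopentyl propanoate (racemic, both diastereomers) | CCC(=O)OC1(C)C(=O)CC(Br)C1=O | intermediate
6 | 1-methyl-2,5-dioxocyclopent-3-en-1-yl propanoate (achiral) | CCC(=O)OC1(C)C(=O)C=CC1=O | intermediate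
7 | 3-chloro-1-methyl-2,5-dioxocyclopent-3-en-1-yl propanoate (racemic) | CCC(=O)OC1(C)C(=O)C=C(Cl)C1=O | intermediate
8 | 3,4-dichloro-1-methyl-2,5-dioxocyclopent-3-en-1-yl propanoate (achiral) | CCC(=O)OC1(C)C(=O)C(Cl)=C(Cl)C1=O | intermediate
9 | (1R)-3,4-dichloro-2-[diazonio(trimethylsilyl)methyl]-1-methyl-2-oxido-5-oxocyclopent-3-en-1-yl propanoate (scandium-bound; the two new centres are transient) | CCC(=O)O[C@]1(C)C([O-])(C([Si](C)(C)C)[N+]#N)C(Cl)=C(Cl)C1=O | intermediate
10 | (1R)-3,4-dichloro-1-methyl-2,6-dioxo-5-(trimethylsilyl)cyclohex-3-en-1-yl propanoate (epimers at the silyl carbon) | CCC(=O)O[C@]1(C)C(=O)C([Si](C)(C)C)C(Cl)=C(Cl)C1=O | intermediate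
11 | (1R)-3,4-dichloro-1-methyl-2,6-dioxocyclohex-3-en-1-yl propanoate | CCC(=O)O[C@]1(C)C(=O)CC(Cl)=C(Cl)C1=O | intermediate
12 | (1R,5E)-3,4-dichloro-5-[(dimethylamino)methylidene]-1-methyl-2,6-dioxocyclohex-3-en-1-yl propanoate (push–pull C=C, geometry labile) | CCC(=O)O[C@]1(C)C(=O)/C(=C\N(C)C)C(Cl)=C(Cl)C1=O | intermediate
13 | (S)-2-methylbutan-1-ol | CC[C@H](C)CO | starting material
14 | (S)-2-methylbutanal | CC[C@H](C)C=O | intermediate
15 | (2E,4S)-2,4-dimethylhex-2-enal | O=C/C(C)=C/[C@@H](C)CC | intermediate
16 | (3E,5E,7S)-5,7-dimethylnona-3,5-dien-2-one | CC(=O)/C=C/C(C)=C/[C@@H](C)CC | intermediate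
17 | lithium (3E,5E,7S)-5,7-dimethylnona-1,3,5-trien-2-olate | [Li]OC(=C)/C=C/C(C)=C/[C@@H](C)CC | intermediate
18 | (1R,5Z)-3-chloro-5-[(dimethylamino)methylidene]-4-[(3E,5E,7S)-5,7-dimethyl-2-oxonona-3,5-dien-1-yl]-1-methyl-2,6-dioxocyclohex-3-en-1-yl propanoate | CCC(=O)O[C@]1(C)C(=O)/C(=C\N(C)C)C(CC(=O)/C=C/C(C)=C/[C@@H](C)CC)=C(Cl)C1=O | intermediate
19 | sclerketide B, (7R)-5-chloro-3-[(1E,3E,5S)-3,5-dimethylhepta-1,3-dien-1-yl]-7-methyl-6,8-dioxo-7,8-dihydro-6H-isochromen-7-yl propanoate | CCC(=O)O[C@]1(C)C(=O)C2=COC(/C=C/C(C)=C/[C@@H](C)CC)=CC2=C(Cl)C1=O | target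

## Step count and weak points

Total step count: 8. Longest linear sequence: 6 (steps 1, 2, 3, 4, 5, 8).

**Step 4 (the new step).**
- Me3SiCHN2 may attack the chlorinated C=C instead of the carbonyl group.
- C7 may migrate instead of the vinyl carbon. That would give a 1,4-dione that loses propanoic acid to a quinone.
- The adduct may close to an epoxide, or the selection between the two carbonyl groups may be poor.

The fallback uses known chemistry only; it sets out from 8 and comes back at 11. The stereocentre is set by a desymmetrising reduction, not by the expansion. Corey–Bakshi–Shibata reduction of 8 uses BH3·SMe2 and 10 mol % (R)-1-methyl-3,3-diphenyltetrahydro-1H,3H-pyrrolo[1,2-c][1,3,2]oxazaborole in THF at −30 °C. This reaction is established for 2-halocycloalkenones and for 2,2-disubstituted cyclopentane-1,3-diones. It reduces one carbonyl group from the face away from the ester and gives (1S,5R)-3,4-dichloro-5-hydroxy-1-methyl-2-oxocyclopent-3-en-1-yl propanoate F1. The quaternary centre is now fixed, and the carbinol centre is erased later. Et3SiCl and imidazole give (1S,5R)-3,4-dichloro-1-methyl-2-oxo-5-[(triethylsilyl)oxy]cyclopent-3-en-1-yl propanoate F2, which stops acyl migration. Only one ketone is left, so the ordinary stoichiometric BF3·OEt2/Me3SiCHN2 homologation (CH2Cl2, −78 °C) can only expand on the wanted side. It gives (1S,2R)-3,4-dichloro-1-methyl-6-oxo-2-[(triethylsilyl)oxy]-5-(trimethylsilyl)cyclohex-3-en-1-yl propanoate F3. HF·pyridine removes both silyl groups to give (1S,2R)-3,4-dichloro-2-hydroxy-1-methyl-6-oxocyclohex-3-en-1-yl propanoate F4. Dess–Martin periodinane then oxidises the carbinol to 11.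

**Step 8.**
- The chloride at C4a sits in a push–pull system between two substituted carbons, so the enolate may add too slowly.
- The enolate may instead attack C1 or the ester.

The fallback sets out from 12 and 16 and comes back at 19. It replaces enolate chemistry by cross-coupling and alkyne cycloisomerisation, the established end game for azaphilones. Ketone 16 is treated with LiN(iPr)2 and ClP(O)(OEt)2 to give diethyl (3E,5E,7S)-5,7-dimethylnona-1,3,5-trien-2-yl phosphate F5. More LiN(iPr)2 (2.2 equiv) eliminates this to (3E,5E,7S)-5,7-dimethylnona-3,5-dien-1-yne F6. Sonogashira coupling of F6 with 12 (PdCl2(PPh3)2, CuI, Et3N, THF, 40 °C) is beta-selective, as with 3,4-dihalobutenolides. It gives (1R,5Z)-3-chloro-5-[(dimethylamino)methylidene]-4-[(3E,5E,7S)-5,7-dimethylnona-3,5-dien-1-yn-1-yl]-1-methyl-2,6-dioxocyclohex-3-en-1-yl propanoate F7. Aqueous CF3CO2H in ClCH2CH2Cl hydrolyses the enaminone to (1R)-3-chloro-4-[(3E,5E,7S)-5,7-dimethylnona-3,5-dien-1-yn-1-yl]-5-(hydroxymethylidene)-1-methyl-2,6-dioxocyclohex-3-en-1-yl propanoate F8. Au(OAc)3 (5 mol %) then closes F8 in the 6-endo-dig mode to 19.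

**Step 3.**
- The second chlorination of the already electron-poor 7 may stall.
- Base or chloride may add to 8.

The fallback sets out from 4 and comes back at 8, so that no ene-dione is handled at all. It is oxidative chlorination of the saturated dione with SOCl2 and pyridine at reflux, proceeding by alpha-sulfinylation, chlorination and elimination. This method is known to turn succinimides and maleimides into dichloromaleimides. It is the second choice because its precedent lies on imides and sulfur-containing by-products are possible. It makes no new isolable compound.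

## Further compounds

F1 | step 4 | (1S,5R)-3,4-dichloro-5-hydroxy-1-methyl-2-oxocyclopent-3-en-1-yl propanoate | CCC(=O)O[C@]1(C)C(=O)C(Cl)=C(Cl)[C@@H]1O
F2 | step 4 | (1S,5R)-3,4-dichloro-1-methyl-2-oxo-5-[(triethylsilyl)oxy]cyclopent-3-en-1-yl propanoate | CCC(=O)O[C@]1(C)C(=O)C(Cl)=C(Cl)[C@@H]1O[Si](CC)(CC)CC
F3 | step 4 | (1S,2R)-3,4-dichloro-1-methyl-6-oxo-2-[(triethylsilyl)oxy]-5-(trimethylsilyl)cyclohex-3-en-1-yl propanoate | CCC(=O)O[C@]1(C)C(=O)C([Si](C)(C)C)C(Cl)=C(Cl)[C@@H]1O[Si](CC)(CC)CC
F4 | step 4 | (1S,2R)-3,4-dichloro-2-hydroxy-1-methyl-6-oxocyclohex-3-en-1-yl propanoate | CCC(=O)O[C@]1(C)C(=O)CC(Cl)=C(Cl)[C@@H]1O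
F5 | step 8 | diethyl (3E,5E,7S)-5,7-dimethylnona-1,3,5-trien-2-yl phosphate | CCOP(=O)(OCC)OC(=C)/C=C/C(C)=C/[C@@H](C)CC
F6 | step 8 | (3E,5E,7S)-5,7-dimethylnona-3,5-dien-1-yne | C#C/C=C/C(C)=C/[C@@H](C)CC
F7 | step 8 | (1R,5Z)-3-chloro-5-[(dimethylamino)methylidene]-4-[(3E,5E,7S)-5,7-dimethylnona-3,5-dien-1-yn-1-yl]-1-methyl-2,6-dioxocyclohex-3-en-1-yl propanoate | CCC(=O)O[C@]1(C)C(=O)/C(=C\N(C)C)C(C#C/C=C/C(C)=C/[C@@H](C)CC)=C(Cl)C1=O
F8 | step 8 | (1R)-3-chloro-4-[(3E,5E,7S)-5,7-dimethylnona-3,5-dien-1-yn-1-yl]-5-(hydroxymethylidene)-1-methyl-2,6-dioxocyclohex-3-en-1-yl propanoate | CCC(=O)O[C@]1(C)C(=O)C(=CO)C(C#C/C=C/C(C)=C/[C@@H](C)CC)=C(Cl)C1=O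
F0 | step 3 | none | none
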